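All runs were computed for substances that don't exist; the scatter is artificial.

Follow one X. It stands in one step of the scheme, J + X → Z, so each X that reacts takes one J with it into Z.

| setting | epsilon | delta | eta | ochre | amber | red |
|---|---|---|---|---|---|---|
| J | 0.80 M | 0.80 M | 0.80 M | 0.80 M | 0.80 M | 0.80 M |
| X | 0.013 M | 0.016 M | 0.020 M | 0.0100 M | 0.0150 M | 0.0250 M |
| D | 20 mol% | 20 mol% | 20 mol% | 20 mol% | 20 mol% | 20 mol% |
| remark | run made earlier | run made earlier | run made earlier |  |  |  |
| time |  |  |  | 1.0 h | 1.0 h | 1.0 h |

- epsilon (time / min: G / %): 8.00: 26; 15.0: 30; 25.0: 27; 30.0: 29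
- delta (time / min: G / %): 2.50: 13; 6.00: 22; 12.0: 31; 30.0: 27
- eta (time / min: G / %): 2.50: 16; 6.00: 22; 12.0: 26; 30.0: 31

(scatter of a reading: 1.5 percentage points)

- amount of G at the end, in percent of the J charged for ochre, amber, red, in this order
- how the row runs (falls all the way / rises, then falls / hardly changes / falls, then rises / rises all the way)

Red's charge gives 3.12 % and ochre's gives 1.25 %: this is the toll, c(X)/c(J), the share of the J charged that X, the limiting reagent of that step, can carry into Z.

The epsilon run, from its second reading on, averages 28.7 % G. Suppose G keeps that share of the J that the toll leaves. Then going from ochre to red lowers G by 0.54 percentage points, which is less than the scatter of 1.5 points. My reckoning therefore gives a flat row; it gives a difference between flasks, not a level.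

The forecast supplies the level, with 28.6 %, 28.5 % and 28.2 %, so that the row hardly changes, and its ground is that “G therefore seems to settle at a fixed share”.

The flask gives 26.5 %, 26.3 % and 26.0 %: the row hardly changes, falling 0.5 points from ochre to red, and ochre lies 2.1 points under the forecast.

    J ⇌ G (K = 0.560, k = 0.00120 s⁻¹)
    G + D ⇌ L + D, rate k2*[D]*[G] forward; the back reaction follows from the equilibrium constant (K = 1.30, k = 0.00160 M⁻¹ s⁻¹)
    L + D ⇌ J + D, rate k3*[D]*[L] forward; the back reaction follows from the equilibrium constant (k = 6.00 × 10⁻⁴ M⁻¹ s⁻¹)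
    J + X → Z (k = 0.0130 M⁻¹ s⁻¹)

At 1.00 h, red holds X at 0 % of its charge and Z at 3.12 % of the J charged, so red has paid its toll of 3.12 %. Amber's toll is 1.88 %, and at 1.00 h amber holds Z at 1.88 % of the J charged.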